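If a longer feed is meant to build more mono adduct, count the turnovers each portion of starting material gets before the clock stops; here are the steps and the flasks.

    starting material + partner → mono adduct + by-product (k1 = 0.0014 M⁻¹ s⁻¹)
    starting material + partner → other mono adduct + by-product (k2 = 1.5 × 10⁻⁴ M⁻¹ s⁻¹)
    partner + mono adduct → double product + by-product (k3 = 0.0029 M⁻¹ s⁻¹)
    partner + other mono adduct → double product + by-product (k4 = 9.7 × 10⁻⁴ M⁻¹ s⁻¹)
    mono adduct → over-reaction product (k5 = 4.3 × 10⁻⁸ s⁻¹)
    gas ⇌ partner, rate k6*(csat - [partner]) (k6 = 6.7 × 10⁻⁴ s⁻¹, csat = 21 mM)
    starting material + mono adduct → side product (k7 = 9.7 × 10⁻⁴ M⁻¹ s⁻¹)

| setting | spring | winter | midnight | autumn |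
|---|---|---|---|---|
| starting material | 0.10 M (fed, over 0.80 h) | 0.10 M (fed, over 1.5 h) | 0.10 M (fed, over 3.0 h) | 0.10 M (fed, over 6.0 h) |
| gas | 21 mM (held) | 21 mM (held) | 21 mM (held) | 21 mM (held) |
| time | 6.0 h | 6.0 h | 6.0 h | 6.0 h |
| remark | the fed solution adds 0.50 times the starting volume | the fed solution adds 0.50 times the starting volume | the fed solution adds 0.50 times the starting volume | the fed solution adds 0.50 times the starting volume |

- percentages count the starting material that a species holds: one side product counts as two
- every charge counts on the volume at the start, and the solution that is fed holds the whole dose
- at the start none of partner is dissolved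
- "hardly changes" means that all values lie within two and a half points (for a concentration: within two and a half percent of the largest)
- run time (spring): 6.0 h

- [mono adduct] at the end for spring, winter, midnight, autumn, in this order
- how that number moves from the first to the last of them (hardly changes / rises all the way / falls, then rises / rises, then falls / falls all the way)

The mono adduct comes from starting material and partner, but partner also takes it on to double product, so its curve has a top; the constant of that second step is 2.07 times the one that makes it, a selectivity factor. The branch to the other mono adduct is smaller, with a constant of 1.5 × 10⁻⁴ M⁻¹ s⁻¹.

Partner starts at nothing, but its transfer from the gas, taken alone, has a half-time of 17.2 min, far below the run time. So I treat the first addition, starting material with partner to mono adduct, as pseudo-first-order at 21 mM, which is a ceiling, and my count runs high.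

The feed is steady, so the average portion arrives at half the dosing time. Spring's figure, 0.593, is the number I carry: the turnover count, the addition's constant times the saturation level times the time the average portion stays in the flask. Winter gets 0.556, midnight 0.476 and autumn 0.318.

With double addition as the sole loss, the top falls at the logarithm of the constants' ratio over that ratio less one, 0.680 turnovers. But starting material takes mono adduct too. With the whole charge spread over the final volume, 0.0667 M, the ratio grows to 4.27 and the top moves to 0.444.

Spring, winter and midnight lie inside that bracket, and autumn lies below it. So I expect a nearly flat start and a low autumn, and my reckoning stops short of the sign among the first flasks.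

The forecast gave 0.01 M, 0.0101 M, 0.0097 M and 0.008 M, shape rises, then falls, and called the first step “a close call against a steady fall”.

The flasks give 0.0101 M, 0.0100 M, 0.00983 M and 0.00806 M: falls all the way. In spring at 6.00 h, the addition makes mono adduct 1.6 times as fast as double addition takes it, and double addition takes it 1.7 times as fast as the side step, so gain over loss stands at 1.00, and spring's 0.593 turnovers end at the top. Autumn, with 0.318 turnovers, holds at 6.00 h 12.1% of its charge as mono adduct, against 15.1% in spring.

(The numbers of this flask are those of an exercise, and the outcome is calculated.)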